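The 1,3-diketone is cut at the bond between its central methylene carbon and the ring B carbonyl carbon. The C7 hydroxyl of ring B (the hydroxylated chromene) stands ortho to the C6 acyl carbon, so its oxygen can tether the central carbon temporarily. In one operation, base joins this oxygen to the chloromethyl carbon of a ring A chloroketone and the tethered enolate closes onto the neighbouring ester (Dieckmann), giving a 2-aroyl-3-hydroxybenzofuran; reductive scission of the furan C2–O bond then frees phenol and methylene. The precursor pair is unprotected: methyl 7-hydroxy-2,2-dimethyl-2H-chromene-6-carboxylate and 2-chloro-1-(2,2-dimethyl-2H-chromen-6-yl)ethanone.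

Key step: step 7

Remark: the target has no stereocentre; 19 is drawn as the diketo tautomer although it should exist largely as a chelated enol, and 3-chloro-3-methylbut-1-yne is taken as a commercial reagent.

Step 1
Reactants: 1 methyl 2,4-dihydroxybenzoate
Product: 2 methyl 2,4-dihydroxy-5-iodobenzoate
Conditions: ICl (1.05 equiv), AcOH, rt
Reagents that add atoms: iodine monochloride, ClI
Why: Electrophilic aromatic iodination should go to C5, which is para to the C2 hydroxyl, ortho to the C4 hydroxyl and unhindered, whereas C3 is flanked by both hydroxyls.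

Step 2
Reactants: 2 methyl 2,4-dihydroxy-5-iodobenzoate; 3 2-methylbut-3-yn-2-ol
Product: 4 methyl 2,4-dihydroxy-5-(3-hydroxy-3-methylbut-1-yn-1-yl)benzoate
Conditions: PdCl2(PPh3)2 (cat.), CuI (cat.), Et3N, THF, rt
Reagents that add atoms: none
Why: Sonogashira coupling of an aryl iodide with a terminal alkyne runs at room temperature, where addition of the free C4 hydroxyl across the new alkyne should stay slow.

Step 3
Reactants: 4 methyl 2,4-dihydroxy-5-(3-hydroxy-3-methylbut-1-yn-1-yl)benzoate
Product: 6 methyl 7-hydroxy-2,2-dimethyl-2H-chromene-6-carboxylate, via Z-alkenyl triol 5 (not isolated)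
Conditions: H2 (1 atm), Pd/CaCO3 poisoned with Pb(OAc)2 (Lindlar type), EtOAc, rt; filter, concentrate; PPTS (cat.), toluene, 80 °C
Reagents that add atoms: none
Why: Syn semi-hydrogenation on the poisoned palladium surface sets the Z alkene, which holds the tertiary allylic alcohol beside the C4 hydroxyl so that mild acid ionises it and the phenol closes the pyran ring (cyclodehydration); only the C4 hydroxyl is ortho to the side chain, so one chromene can form.

Step 4
Reactants: 7 4-bromophenol; 8 3-chloro-3-methylbut-1-yne
Product: 9 1-bromo-4-[(2-methylbut-3-yn-2-yl)oxy]benzene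
Conditions: DBU, CuCl2 (cat.), MeCN, 0 °C to rt
Reagents that add atoms: none
Why: Copper-catalysed propargylic etherification, in which the phenoxide captures the copper-activated tertiary propargylic electrophile at the tertiary carbon, is a standard way to aryl 1,1-dimethylpropargyl ethers.

Step 5
Reactants: 9 1-bromo-4-[(2-methylbut-3-yn-2-yl)oxy]benzene
Product: 12 6-bromo-2,2-dimethyl-2H-chromene, via allenylphenol 10 (not isolated), via ortho-quinone methide 11 (not isolated)
Conditions: N,N-diethylaniline, 190 °C
Reagents that add atoms: none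
Why: Thermal aryl propargyl ether Claisen rearrangement, enolisation, 1,5-hydrogen shift and oxa-6π electrocyclisation should give the chromene, and the para bromine makes both ortho positions equivalent so only one product can form.

Step 6
Reactants: 12 6-bromo-2,2-dimethyl-2H-chromene; 13 2-chloro-N-methoxy-N-methylacetamide
Product: 16 2-chloro-1-(2,2-dimethyl-2H-chromen-6-yl)ethan-1-one, via aryllithium 14 (not isolated), via lithium hemiaminal adduct 15 (not isolated)
Conditions: n-BuLi, THF, −78 °C; then 13, −78 °C; 1 M HCl, −78 to 0 °C
Reagents that add atoms: none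
Why: Bromine–lithium exchange and addition to the N-methoxy-N-methylamide (Weinreb ketone synthesis) give a chelated tetrahedral adduct that survives until the acidic quench, which prevents over-addition; its new carbon centre is racemic and is lost on collapse to the ketone.

Step 7
Reactants: 6 methyl 7-hydroxy-2,2-dimethyl-2H-chromene-6-carboxylate; 16 2-chloro-1-(2,2-dimethyl-2H-chromen-6-yl)ethan-1-one
Product: 18 (2,2-dimethyl-2H-chromen-6-yl)(3-hydroxy-7,7-dimethyl-7H-furo[3,2-g]chromen-2-yl)methanone, via phenacyl ether keto ester 17 (not isolated)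
Conditions: K2CO3 (3 equiv), DMF, rt then 80 °C; dilute HCl work-up
Reagents that add atoms: none
Why: Carbonate deprotonates the C7 hydroxyl of 6 and the phenoxide displaces chloride from the primary α-carbon of 16 (SN2, Williamson etherification) to give 17; carbonate then forms the ketone enolate at the new OCH2 group, which adds to the ortho ester carbonyl and expels methoxide (Dieckmann condensation). The furan ring closes in the 5-exo-trig mode, and the resulting 2-aroylbenzofuran-3(2H)-one tautomerises to the aromatic 3-hydroxybenzofuran, whose deprotonation by carbonate should pull the sequence to completion. The closest known reaction type is the tandem O-alkylation and Dieckmann cyclisation of salicylate esters with phenacyl halides to 2-aroyl-3-hydroxybenzofurans. No stereocentre is formed. Only chemoselectivity is needed, O-alkylation first and then C-acylation by the tethered ester alone, and the ortho relation of the C7 hydroxyl and the C6 ester on ring B secures both by making the carbon–carbon bond formation intramolecular and five-membered.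

Step 8
Reactants: 18 (2,2-dimethyl-2H-chromen-6-yl)(3-hydroxy-7,7-dimethyl-7H-furo[3,2-g]chromen-2-yl)methanone
Product: 19 glyinflanin D, 1-(2,2-dimethyl-2H-chromen-6-yl)-3-(7-hydroxy-2,2-dimethyl-2H-chromen-6-yl)propane-1,3-dione
Conditions: Zn dust, AcOH–THF, 40 °C
Reagents that add atoms: none
Why: Proposed new method: in acetic acid the 3-hydroxybenzofuran should equilibrate with its 2-aroylbenzofuran-3(2H)-one tautomer, in which the C2–O bond sits on an sp3 carbon between two carbonyl groups; two single-electron transfers from zinc to this α-aryloxy-1,3-diketone should expel the ring B phenoxide and leave the diketone enolate, which the solvent protonates, while zinc should be too weak a reductant to touch the chelated enol, the chromene alkenes or the product; the closest known reaction type is the zinc–acetic acid (or SmI2) cleavage of α-aryloxy ketones such as phenacyl aryl ethers, not yet shown on an enolised 2-acyl-3-hydroxybenzofuran.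

Compound list
1 | methyl 2,4-dihydroxybenzoate | COC(=O)c1ccc(O)cc1O | starting material
2 | methyl 2,4-dihydroxy-5-iodobenzoate | COC(=O)c1cc(I)c(O)cc1O | intermediate
3 | 2-methylbut-3-yn-2-ol | CC(C)(O)C#C | starting material
4 | methyl 2,4-dihydroxy-5-(3-hydroxy-3-methylbut-1-yn-1-yl)benzoate | COC(=O)c1cc(C#CC(C)(C)O)c(O)cc1O | intermediate
5 | methyl 2,4-dihydroxy-5-[(1Z)-3-hydroxy-3-methylbut-1-en-1-yl]benzoate (Z-alkenyl triol, formed in step 3) | COC(=O)c1cc(/C=C\C(C)(C)O)c(O)cc1O | intermediate
6 | methyl 7-hydroxy-2,2-dimethyl-2H-chromene-6-carboxylate | COC(=O)c1cc2c(cc1O)OC(C)(C)C=C2 | intermediate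
7 | 4-bromophenol | Oc1ccc(Br)cc1 | starting material
8 | 3-chloro-3-methylbut-1-yne | CC(C)(Cl)C#C | starting material
9 | 1-bromo-4-[(2-methylbut-3-yn-2-yl)oxy]benzene | CC(C)(C#C)Oc1ccc(Br)cc1 | intermediate
10 | 4-bromo-2-(3-methylbuta-1,2-dien-1-yl)phenol (allenylphenol, formed in step 5) | CC(C)=C=Cc1cc(Br)ccc1O | intermediate
11 | (6Z)-4-bromo-6-(3-methylbut-2-en-1-ylidene)cyclohexa-2,4-dien-1-one (ortho-quinone methide, formed in step 5) | O=C1C=CC(Br)=C/C1=C/C=C(C)C | intermediate
12 | 6-bromo-2,2-dimethyl-2H-chromene | CC1(C)C=Cc2cc(Br)ccc2O1 | intermediate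
13 | 2-chloro-N-methoxy-N-methylacetamide | CON(C)C(=O)CCl | starting material
14 | (2,2-dimethyl-2H-chromen-6-yl)lithium (aryllithium, formed in step 6) | [Li]c1ccc2OC(C)(C)C=Cc2c1 | intermediate
15 | lithium 2-chloro-1-(2,2-dimethyl-2H-chromen-6-yl)-1-[methoxy(methyl)amino]ethan-1-olate, racemic (hemiaminal adduct, formed in step 6) | [Li+].[O-]C(CCl)(N(C)OC)c1ccc2OC(C)(C)C=Cc2c1 | intermediate
16 | 2-chloro-1-(2,2-dimethyl-2H-chromen-6-yl)ethan-1-one | CC1(C)C=Cc2cc(C(=O)CCl)ccc2O1 | intermediate
17 | methyl 7-[2-(2,2-dimethyl-2H-chromen-6-yl)-2-oxoethoxy]-2,2-dimethyl-2H-chromene-6-carboxylate (phenacyl ether keto ester, formed in step 7) | COC(=O)c1cc2c(cc1OCC(=O)c1ccc3OC(C)(C)C=Cc3c1)OC(C)(C)C=C2 | intermediate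
18 | (2,2-dimethyl-2H-chromen-6-yl)(3-hydroxy-7,7-dimethyl-7H-furo[3,2-g]chromen-2-yl)methanone | CC1(C)C=Cc2cc(C(=O)c3oc4cc5OC(C)(C)C=Cc5cc4c3O)ccc2O1 | intermediate
19 | glyinflanin D, 1-(2,2-dimethyl-2H-chromen-6-yl)-3-(7-hydroxy-2,2-dimethyl-2H-chromen-6-yl)propane-1,3-dione | CC1(C)C=Cc2cc(C(=O)CC(=O)c3cc4c(cc3O)OC(C)(C)C=C4)ccc2O1 | target

Total step count: 8. Longest linear sequence: 5 steps (steps 1, 2, 3, 7, 8 or steps 4, 5, 6, 7, 8).

Steps most likely to fail

Step 8. The enol form dominates and its C2–O bond lies in the plane of the π system, so ketonisation may be too slow for electron transfer to end in scission. Forcing the reduction with a stronger reductant or heat may instead reduce the aroyl carbonyl or remove the C3 oxygen. The fallback uses known chemistry, sets out from 6 and 12 and comes back at 19. Compound 6 would be protected (NaH, MOMCl, THF, 0 °C) as methyl 7-(methoxymethoxy)-2,2-dimethyl-2H-chromene-6-carboxylate F1, so that no phenoxide deactivates the ester. Compound 12 would be lithiated (n-BuLi, THF, −78 °C) and acylated with N-methoxy-N-methylacetamide to give 1-(2,2-dimethyl-2H-chromen-6-yl)ethan-1-one F2. The lithium enolate of F2 (LiHMDS in excess, THF, −78 °C to rt) would undergo crossed Claisen condensation with F1 to give 1-(2,2-dimethyl-2H-chromen-6-yl)-3-[7-(methoxymethoxy)-2,2-dimethyl-2H-chromen-6-yl]propane-1,3-dione F3. Dilute HCl in MeOH at 40 °C would then remove the acetal to give 19.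

Step 2. The free C4 hydroxyl may add across the newly installed alkyne under the palladium–copper conditions (5-endo-dig cycloisomerisation to a furan), or the alkyne may dimerise oxidatively. The fallback sets out from 2 and comes back at 6. A Heck reaction of 2 with 2-methylbut-3-en-2-ol under ligand-free phase-transfer conditions (Pd(OAc)2, Bu4NCl, NaHCO3, DMF, 80 °C) would give methyl 2,4-dihydroxy-5-[(1E)-3-hydroxy-3-methylbut-1-en-1-yl]benzoate F4, an alkene that cannot close to a furan. PPTS in toluene at reflux would ionise the tertiary allylic alcohol; the ortho-quinone methide so formed no longer carries the original alkene geometry and should close by oxa-6π electrocyclisation to 6.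

Step 6. The aryllithium may act as a base toward the acidic α-protons of the chloroacetamide or attack its carbon–chlorine bond, returning debrominated chromene instead of ketone. The fallback sets out from 12 and comes back at 16. Stille coupling of 12 with tributyl(1-ethoxyvinyl)stannane (Pd(PPh3)4, toluene, 100 °C) would give 6-(1-ethoxyethenyl)-2,2-dimethyl-2H-chromene F5. NCS in THF–water at 0 °C would chlorinate the enol ether, which is far more nucleophilic than the chromene alkene, and hydrolysis of the resulting oxocarbenium ion should give 16.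

Further compounds
F1 | step 8 | methyl 7-(methoxymethoxy)-2,2-dimethyl-2H-chromene-6-carboxylate | COCOc1cc2OC(C)(C)C=Cc2cc1C(=O)OC
F2 | step 8 | 1-(2,2-dimethyl-2H-chromen-6-yl)ethan-1-one | CC(=O)c1ccc2OC(C)(C)C=Cc2c1
F3 | step 8 | 1-(2,2-dimethyl-2H-chromen-6-yl)-3-[7-(methoxymethoxy)-2,2-dimethyl-2H-chromen-6-yl]propane-1,3-dione | COCOc1cc2OC(C)(C)C=Cc2cc1C(=O)CC(=O)c1ccc2OC(C)(C)C=Cc2c1
F4 | step 2 | methyl 2,4-dihydroxy-5-[(1E)-3-hydroxy-3-methylbut-1-en-1-yl]benzoate | COC(=O)c1cc(/C=C/C(C)(C)O)c(O)cc1O
F5 | step 6 | 6-(1-ethoxyethenyl)-2,2-dimethyl-2H-chromene | CCOC(=C)c1ccc2OC(C)(C)C=Cc2c1
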